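A direct plan would tribrominate 4-methylcatechol A1 to 3,4,6-tribromo-5-methylbenzene-1,2-diol A2, oxidise A2 to its o-quinone A3, let A3 tautomerise under acid to the 2-hydroxy-p-quinone methide A4 and let A4 take up pyrrolidin-2-one A5 through nitrogen at the exocyclic carbon, so that the benzylic C–N bond would be made last.
The tautomerisation of A3 to A4 would be weak, since it would need proton loss from a methyl group wedged between two bromines and would compete with dimerisation and hydration of A4.
The 1,6-addition would be weak, since the neutral lactam A5 would be a poor nucleophile that can react at O or N and would have to outrun water and the catechols present.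
The oxidation would be weak, since the product catechol could exchange redox state with A3 and A4 in the flask and be over-oxidised.

The strategy exploits the lone methylene that bridges lactam N1 and arene C1, para to the C4 hydroxyl (benzyl numbering): it is at the oxidation level of formaldehyde. The route therefore rests on the aryl–CH2 bond, not the CH2–N bond. Pyrrolidin-2-one 1 takes up formaldehyde 2 at nitrogen, and the derived N-acyliminium ion attacks catechol 3 para to one hydroxyl (Tscherniac–Einhorn amidomethylation). One flask joins three commodity components into the whole C–N skeleton, the ring acting as nucleophile, no oxidant needed. The three bromines then fill the three ring positions left, each ortho or para to a hydroxyl. No quinone, quinone methide or lactam N-nucleophile appears.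

Key step: step 1

Remark: paraformaldehyde is counted as its monomer, formaldehyde 2, for numbering and atom count. The target has no stereocentre.

Step 1
Reactants: 1 pyrrolidin-2-one; 2 formaldehyde (used as paraformaldehyde); 3 benzene-1,2-diol (catechol)
Product: 6 1-(3,4-dihydroxybenzyl)pyrrolidin-2-one, via 1-(hydroxymethyl)pyrrolidin-2-one 4 (not isolated), via 1-methylidene-2-oxopyrrolidin-1-ium trifluoroacetate 5 (not isolated)
Conditions: 1 (1.05 equiv), (CH2O)n (1.0 equiv), K2CO3 (2 mol%), neat, 80 °C, 2 h; then added dropwise to 3 (3 equiv) in CF3CO2H/CH2Cl2 (1:1), 0 °C → rt, 4 h; aq. NaHCO3/EtOAc; excess 3 sublimed off (Kugelrohr), crystallisation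
Reagents that add atoms: none
Why: K2CO3-catalysed addition of the N–H of 1 to formaldehyde first converts all of 2 into the hemiaminal 4, so that the arene never meets free aldehyde; in CF3CO2H 4 loses water to the N-acyliminium ion 5, a small cationic carbon electrophile, which is attacked by catechol in an electrophilic aromatic substitution that forms the aryl–CH2 bond. This is a Tscherniac–Einhorn amidomethylation run as a telescoped three-component amide–formaldehyde–arene condensation, and the closest known reaction type is the acid-mediated amidomethylation of phenols by N-(hydroxymethyl)amides and N-(hydroxymethyl)lactams. No ring is closed and no stereocentre is formed. The step needs attack at C4 and not at C3 of catechol: C4 is para to one hydroxyl and has no ortho substituent, whereas C3 is flanked by a hydroxyl, so the bulky solvated cation should prefer C4. It also needs a single substitution and C- over O-attack: the threefold excess of 3 and the acid-bound, inductively withdrawing amidomethyl group of 6 should hold back a second attack, and an O-bound aryloxymethyl lactam is an N,O-acetal that re-ionises to 5 in the acid and drains to the C-bound product. The short time at or below room temperature should keep the acid from re-ionising the new p-hydroxybenzyl–nitrogen bond.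

Step 2
Reactants: 6 1-(3,4-dihydroxybenzyl)pyrrolidin-2-one
Product: 7 1-(2,3,6-tribromo-4,5-dihydroxybenzyl)pyrrolidin-2-one (target)
Conditions: Br2 (3.05 equiv), AcOH, 10 °C → rt, 2 h; aq. NaHSO3; precipitation from water
Reagents that add atoms: bromine, BrBr
Why: Electrophilic aromatic bromination: the three remaining ring positions of 6 (C2 and C5, each ortho to a hydroxyl, and C6, para to one) are all activated, so three equivalents of Br2 should fill them in AcOH while the lactam and the benzylic C–N bond on the increasingly electron-poor ring stay intact, and NaHSO3 returns any o-quinone to the catechol; no stereocentre is formed.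

Compound list
1 | pyrrolidin-2-one | O=C1CCCN1 | starting material
2 | formaldehyde (used as paraformaldehyde) | C=O | starting material
3 | benzene-1,2-diol (catechol) | Oc1ccccc1O | starting material
4 | 1-(hydroxymethyl)pyrrolidin-2-one | O=C1CCCN1CO | intermediate (not isolated)
5 | 1-methylidene-2-oxopyrrolidin-1-ium trifluoroacetate (N-acyliminium ion) | C=[N+]1CCCC1=O.[O-]C(=O)C(F)(F)F | intermediate (not isolated)
6 | 1-(3,4-dihydroxybenzyl)pyrrolidin-2-one | O=C1CCCN1Cc1ccc(O)c(O)c1 | intermediate
7 | 1-(2,3,6-tribromo-4,5-dihydroxybenzyl)pyrrolidin-2-one | O=C1CCCN1Cc1c(Br)c(O)c(O)c(Br)c1Br | target

Total step count: 2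
Longest linear sequence: 2

Steps most likely to fail (the route has only two steps, so the key step is entered twice, once for each of its two independent failure processes):

Step 1, aromatic substitution stage. The cation may attack next to a hydroxyl (C3 of catechol), the product may be amidomethylated a second time, or the acid may re-ionise the new benzyl–nitrogen bond and pass the benzyl group to excess catechol. The fallback keeps the C–C bond formation but masks the phenols. It sets out from 4, which would be made from 1 and 2 as in step 1 and crystallised. Compound 4 and 1,2-dimethoxybenzene (veratrole) F1 (2 equiv) in CF3CO2H at rt should give 1-(3,4-dimethoxybenzyl)pyrrolidin-2-one F2, since the dimethyl ether is substituted reliably at C4 and carries no free phenol for O-attack. BBr3 (3.5 equiv) in CH2Cl2, −78 °C → rt, would then cleave both ethers and come back to the route at 6.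

Step 1, formaldehyde stage. The hemiaminal 4 may revert in the acid to the lactam and free formaldehyde, which would bridge catechol units through methylene groups (phenol–formaldehyde condensation) and give the methylenebis-lactam. The fallback gives up formaldehyde and makes the CH2–N bond by alkylation. It sets out from 1, which would be deprotonated (NaH, DMF, 0 °C) and alkylated with 4-(chloromethyl)-1,2-dimethoxybenzene (3,4-dimethoxybenzyl chloride) F3 to give 1-(3,4-dimethoxybenzyl)pyrrolidin-2-one F2. BBr3 (3.5 equiv) in CH2Cl2, −78 °C → rt, would come back to the route at 6.

Step 2. Bromine may oxidise the catechol to an o-quinone, attack ipso at the ring carbon para to a free hydroxyl with loss of the lactam-bearing methylene (bromodealkylation), or stall before the third bromination at the position between hydroxyl and CH2N. The fallback brominates the ring while the phenols are masked as methyl ethers, which cannot be oxidised to a quinone and offer no dienone pathway for ipso loss. It sets out from 4 and passes through the dimethyl ether F2 made as in the first fallback. Br2 (3.5 equiv) and FeBr3 (10 mol%) in CH2Cl2, 0 °C → reflux, should give 1-(2,3,6-tribromo-4,5-dimethoxybenzyl)pyrrolidin-2-one F4. BBr3 (4 equiv) in CH2Cl2, −78 °C → rt, would then free both phenols and come back to the route at 7.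

Further compounds
F1 | step 1 | 1,2-dimethoxybenzene (veratrole) | COc1ccccc1OC
F2 | step 1 | 1-(3,4-dimethoxybenzyl)pyrrolidin-2-one | COc1ccc(CN2CCCC2=O)cc1OC
F3 | step 1 | 4-(chloromethyl)-1,2-dimethoxybenzene (3,4-dimethoxybenzyl chloride) | COc1ccc(CCl)cc1OC
F4 | step 2 | 1-(2,3,6-tribromo-4,5-dimethoxybenzyl)pyrrolidin-2-one | O=C1CCCN1Cc1c(Br)c(OC)c(OC)c(Br)c1Br
A1 | direct plan | 4-methylbenzene-1,2-diol (4-methylcatechol) | Cc1ccc(O)c(O)c1
A2 | direct plan | 3,4,6-tribromo-5-methylbenzene-1,2-diol | Cc1c(Br)c(O)c(O)c(Br)c1Br
A3 | direct plan | 3,4,6-tribromo-5-methylcyclohexa-3,5-diene-1,2-dione | CC1=C(Br)C(=O)C(=O)C(Br)=C1Br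
A4 | direct plan | 2,3,5-tribromo-6-hydroxy-4-methylidenecyclohexa-2,5-dien-1-one | C=C1C(Br)=C(O)C(=O)C(Br)=C1Br
A5 | direct plan | pyrrolidin-2-one | O=C1CCCN1
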